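The chain between the furan ring and the butenolide ring holds two E-trisubstituted alkenes, each inside a CH2–CH2–CH=C(CH3) unit whose four carbons map onto C2–C5 of 2,3-dihydrofuran. Everything rests on cutting both carbon–carbon bonds at that methyl-bearing sp2 carbon. In one operation a mixed alkyl(dihydrofuranyl)cuprate rearranges with loss of the ring C–O bond and the resulting alkenylcopper is methylated, which fixes the E geometry and frees a hydroxyethyl handle for the next round. The precursor pairs the citronellol-derived (S)-6-silyloxy-4-methylhexyllithium with 5-lithio-2,3-dihydrofuran. The E-alkylidene butenolide ring is built last from an ynoate.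

Key step: step 5

Remark: the exocyclic alkene of the target is read as E (side chain trans to the ring oxygen, cis to C4 of the butenolide), and (S)-citronellol of high enantiomeric purity is assumed, because its stereocentre is carried through unchanged.

Step 1
Reactants: 1 (S)-citronellol
Product: 2 (S)-tert-butyl[(3,7-dimethyloct-6-en-1-yl)oxy]dimethylsilane
Conditions: TBSCl, imidazole, CH2Cl2, 0 → 20 °C
Reagents that add atoms: tert-butyldimethylsilyl chloride, CC(C)(C)[Si](C)(C)Cl
Why: Imidazole-promoted silylation of the only hydroxyl (silyl ether protection) gives an ether that should tolerate t-BuLi, cuprates and organozinc reagents and leaves the stereocentre untouched.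

Step 2
Reactants: 2 (S)-tert-butyl[(3,7-dimethyloct-6-en-1-yl)oxy]dimethylsilane
Product: 4 (S)-6-(tert-butyldimethylsilyloxy)-4-methylhexan-1-ol, via ozonide 3 (not isolated)
Conditions: O3, CH2Cl2, −78 °C; then NaBH4, MeOH, −78 → 20 °C
Reagents that add atoms: ozone, [O-][O+]=O
Why: Ozonolysis cleaves the single alkene and the borohydride work-up reduces the ozonide straight to the primary alcohol, so the carbon three atoms from the stereocentre becomes the future carbanion site while the silyl ether is untouched.

Step 3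
Reactants: 4 (S)-6-(tert-butyldimethylsilyloxy)-4-methylhexan-1-ol
Product: 5 (S)-tert-butyl[(6-iodo-3-methylhexyl)oxy]dimethylsilane
Conditions: PPh3, imidazole, I2, CH2Cl2, 0 → 20 °C
Reagents that add atoms: iodine, II
Why: Appel-type iodination converts the primary alcohol by SN2 displacement of the alkoxyphosphonium ion, and the imidazole buffer should keep the silyl ether intact.

Step 4
Reactants: 6 2,3-dihydrofuran
Product: 7 5-lithio-2,3-dihydrofuran
Conditions: 6 (1.1 equiv), t-BuLi (1.0 equiv), THF–pentane, −78 → 0 °C, 30 min; obtained as a solution and used at once (a fresh batch is made before step 5 and again before step 7)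
Reagents that add atoms: tert-butyllithium, [Li]C(C)(C)C
Why: Direct α-lithiation of the cyclic enol ether removes the vinylic hydrogen on the oxygen-bearing carbon, which is acidified by the adjacent oxygen, and the slight excess of 6 ensures that no t-BuLi is carried into the cuprate step.

Step 5
Reactants: 5 (S)-tert-butyl[(6-iodo-3-methylhexyl)oxy]dimethylsilane; 7 5-lithio-2,3-dihydrofuran; 8 iodomethane
Product: 12 (S,E)-10-(tert-butyldimethylsilyloxy)-4,8-dimethyldec-3-en-1-ol, via alkyllithium 9 (not isolated), via mixed cuprate 10 (not isolated), via alkenylcopper alkoxide 11 (not isolated)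
Conditions: 5, t-BuLi (2.05 equiv), Et2O–pentane, −78 °C; CuBr·SMe2 (1.0 equiv), Me2S–Et2O, −78 → −40 °C; 7 (1.0 equiv, THF solution from step 4) added at −78 °C, then → 20 °C; MeI (excess), 0 → 20 °C; aq NH4Cl–NH3
Reagents that add atoms: 5-lithio-2,3-dihydrofuran (7), [Li]C1=CCCO1; iodomethane (8), CI
Why: Iodine–lithium exchange and CuBr·SMe2 give the alkylcopper, which binds 7 to form the 1:1 mixed cuprate 10, so the chiral alkyl group is the only ligand able to migrate and none of it is sacrificed. On warming, that group shifts from copper to the metal-bearing sp2 carbon (1,2-metallate rearrangement), entering anti to the ring C–O bond and expelling the alkoxide with inversion at that carbon. The alkenylcopper 11 therefore carries copper cis to the CH2CH2OLi arm and is methylated by iodomethane with retention, so the alkyl–C(sp2) and methyl–C(sp2) bonds are both made in one flask. The closest known reaction type is the 1,2-metallate rearrangement of cuprates of α-lithiated cyclic enol ethers with electrophilic trapping, a relative of the Zweifel olefination and the Matteson homologation. No ring is closed (the dihydrofuran ring is opened) and no stereocentre is formed, the existing one lying three carbons from the metal and staying untouched. The selectivity needed is alkene geometry, and the five-membered ring secures it by holding O and C3 cis, so that inversion followed by retention can only give the E-alkene.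

Step 6
Reactants: 12 (S,E)-10-(tert-butyldimethylsilyloxy)-4,8-dimethyldec-3-en-1-ol
Product: 13 (S,E)-tert-butyl[(10-iodo-3,7-dimethyldec-7-en-1-yl)oxy]dimethylsilane
Conditions: PPh3, imidazole, I2, CH2Cl2, 0 → 20 °C
Reagents that add atoms: iodine, II
Why: Appel-type iodination of the primary homoallylic alcohol proceeds by SN2 at carbon and should not touch the trisubstituted alkene or the silyl ether.

Step 7
Reactants: 13 (S,E)-tert-butyl[(10-iodo-3,7-dimethyldec-7-en-1-yl)oxy]dimethylsilane; 7 5-lithio-2,3-dihydrofuran (fresh batch from step 4); 8 iodomethane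
Product: 17 (S,3E,7E)-14-(tert-butyldimethylsilyloxy)-4,8,12-trimethyltetradeca-3,7-dien-1-ol, via homoallyllithium 14 (not isolated), via mixed cuprate 15 (not isolated), via alkenylcopper alkoxide 16 (not isolated)
Conditions: 13, t-BuLi (2.05 equiv), Et2O–pentane, −78 °C; CuBr·SMe2 (1.0 equiv), Me2S–Et2O, −78 → −40 °C; 7 (1.0 equiv, THF solution from step 4) added at −78 °C, then → 20 °C; MeI (excess), 0 → 20 °C; aq NH4Cl–NH3
Reagents that add atoms: 5-lithio-2,3-dihydrofuran (7), [Li]C1=CCCO1; iodomethane (8), CI
Why: The same 1,2-metallate rearrangement with methylation is repeated on the homoallylic organolithium, which keeps its constitution and alkene geometry at low temperature, and the ring constraint again dictates the E geometry of the second alkene.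

Step 8
Reactants: 17 (S,3E,7E)-14-(tert-butyldimethylsilyloxy)-4,8,12-trimethyltetradeca-3,7-dien-1-ol
Product: 18 (S,7E,11E)-tert-butyl[(14-iodo-3,7,11-trimethyltetradeca-7,11-dien-1-yl)oxy]dimethylsilane
Conditions: PPh3, imidazole, I2, CH2Cl2, 0 → 20 °C
Reagents that add atoms: iodine, II
Why: Appel-type iodination again turns the primary alcohol into the iodide by SN2 displacement without affecting the two alkenes or the silyl ether.

Step 9
Reactants: 18 (S,7E,11E)-tert-butyl[(14-iodo-3,7,11-trimethyltetradeca-7,11-dien-1-yl)oxy]dimethylsilane; 19 3-bromofuran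
Product: 21 tert-butyl{[(S,7E,11E)-14-(furan-3-yl)-3,7,11-trimethyltetradeca-7,11-dien-1-yl]oxy}dimethylsilane, via alkylzinc iodide 20 (not isolated)
Conditions: Zn dust (activated with BrCH2CH2Br and Me3SiCl), LiCl, THF, 40 °C; then 19, Pd(OAc)2 (2 mol %), SPhos (4 mol %), THF, 20 → 50 °C
Reagents that add atoms: 3-bromofuran (19), Brc1ccoc1
Why: Zinc insertion into the primary iodide gives an alkylzinc iodide that should undergo Negishi sp3–sp2 cross-coupling with 3-bromofuran at zerovalent palladium carrying a bulky biarylphosphine, which favours reductive elimination over β-hydride elimination and tolerates the silyl ether.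

Step 10
Reactants: 21 tert-butyl{[(S,7E,11E)-14-(furan-3-yl)-3,7,11-trimethyltetradeca-7,11-dien-1-yl]oxy}dimethylsilane
Product: 22 (S,7E,11E)-14-(furan-3-yl)-3,7,11-trimethyltetradeca-7,11-dien-1-ol
Conditions: Bu4NF, THF, 0 → 20 °C
Reagents that add atoms: none
Why: Fluoride-mediated desilylation frees the primary alcohol under non-acidic conditions that spare the acid-sensitive 3-alkylfuran.

Step 11
Reactants: 22 (S,7E,11E)-14-(furan-3-yl)-3,7,11-trimethyltetradeca-7,11-dien-1-ol
Product: 23 (S,7E,11E)-14-(furan-3-yl)-3,7,11-trimethyltetradeca-7,11-dienal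
Conditions: Dess–Martin periodinane, NaHCO3, CH2Cl2, 0 → 20 °C
Reagents that add atoms: none
Why: Dess–Martin oxidation under bicarbonate buffer stops at the aldehyde and should leave the furan and the alkenes alone, and the stereocentre is β to the carbonyl and cannot epimerise by enolisation.

Step 12
Reactants: 23 (S,7E,11E)-14-(furan-3-yl)-3,7,11-trimethyltetradeca-7,11-dienal
Product: 25 3-[(S,3E,7E)-4,8,12-trimethyltetradeca-3,7-dien-13-yn-1-yl]furan, via enol nonaflate 24 (not isolated)
Conditions: C4F9SO2F (1.2 equiv), P2-Et phosphazene base (2.5 equiv), DMF, −20 → 20 °C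
Reagents that add atoms: none
Why: Enolisation and O-sulfonylation give the alkenyl nonaflate, from which the strong non-nucleophilic phosphazene base eliminates nonaflate to the terminal alkyne (one-pot carbonyl-to-alkyne conversion through an enol sulfonate), with no added carbon and under conditions that are neither acidic nor oxidising.

Step 13
Reactants: 25 3-[(S,3E,7E)-4,8,12-trimethyltetradeca-3,7-dien-13-yn-1-yl]furan; 26 methyl chloroformate
Product: 28 methyl (S,8E,12E)-15-(furan-3-yl)-4,8,12-trimethylpentadeca-8,12-dien-2-ynoate, via lithium acetylide 27 (not isolated)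
Conditions: n-BuLi (1.05 equiv), THF, −78 °C; then ClCO2Me, −78 → 0 °C
Reagents that add atoms: methyl chloroformate (26), COC(=O)Cl
Why: Deprotonation of the terminal alkyne, which is far more acidic than the furan C–H bonds, followed by C-acylation of the lithium acetylide with the chloroformate gives the ynoate.

Step 14
Reactants: 28 methyl (S,8E,12E)-15-(furan-3-yl)-4,8,12-trimethylpentadeca-8,12-dien-2-ynoate
Product: 30 methyl (S,2E,8E,12E)-15-(furan-3-yl)-2-iodo-4,8,12-trimethylpentadeca-2,8,12-trienoate, via α-stannyl enoate 29 (not isolated)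
Conditions: Bu3SnH (1.1 equiv), Pd(PPh3)4 (3 mol %), THF, 0 → 20 °C; then I2 (to persisting colour), CH2Cl2, 0 °C, dark; aq Na2S2O3
Reagents that add atoms: iodine, II
Why: Palladium-catalysed hydrostannation adds H and Sn syn across the ynoate with tin at the α-carbon, and iododestannylation with retention then gives the α-iodo enoate with the chain cis to the ester, iodine reacting much faster at the C–Sn bond than at the furan or the alkenes.

Step 15
Reactants: 30 methyl (S,2E,8E,12E)-15-(furan-3-yl)-2-iodo-4,8,12-trimethylpentadeca-2,8,12-trienoate; 31 propanoic acid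
Product: 33 methyl (S,2E,8E,12E)-15-(furan-3-yl)-4,8,12-trimethyl-2-(propanoyloxy)pentadeca-2,8,12-trienoate, via cuprous propanoate 32 (not isolated)
Conditions: 31 (2.2 equiv), Cu2O (1.1 equiv), PhMe, reflux with removal of H2O; evaporate; then 30, NMP, 20 → 60 °C, dark
Reagents that add atoms: propanoic acid (31), CCC(=O)O
Why: Ullmann-type C–O coupling of the activated alkenyl iodide with the cuprous carboxylate should occur with retention of alkene geometry, giving the E-enol propanoate whose acyloxy group is trans to the chain.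

Step 16
Reactants: 33 methyl (S,2E,8E,12E)-15-(furan-3-yl)-4,8,12-trimethyl-2-(propanoyloxy)pentadeca-2,8,12-trienoate
Product: 34 (E)-5-[(2S,6E,10E)-13-(furan-3-yl)-2,6,10-trimethyltrideca-6,10-dien-1-ylidene]-4-hydroxy-3-methylfuran-2(5H)-one
Conditions: LiN(SiMe3)2 (2.2 equiv), THF, −78 → 0 °C; cold dilute HCl to pH 3
Reagents that add atoms: none
Why: In this Dieckmann condensation the propanoate enolate attacks the neighbouring methyl ester in a 5-exo-trig closure, and loss of methoxide gives the tetronate anion, whose formation drives the reaction and whose exocyclic alkene keeps the geometry of the enol ester (chain trans to the ring oxygen).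

Step 17
Reactants: 34 (E)-5-[(2S,6E,10E)-13-(furan-3-yl)-2,6,10-trimethyltrideca-6,10-dien-1-ylidene]-4-hydroxy-3-methylfuran-2(5H)-one; 35 hexadecanoyl chloride
Product: 36 (E)-5-[(2S,6E,10E)-13-(furan-3-yl)-2,6,10-trimethyltrideca-6,10-dien-1-ylidene]-3-methyl-2-oxo-2,5-dihydrofuran-4-yl hexadecanoate
Conditions: 35 (1.1 equiv), Et3N (1.3 equiv), CH2Cl2, 0 °C, dark
Reagents that add atoms: hexadecanoyl chloride (35), CCCCCCCCCCCCCCCC(=O)Cl
Why: O-Acylation of the vinylogous acid at O4 with the acid chloride and a tertiary amine is the kinetic pathway because C3 is already substituted, and it should give the enol palmitate without touching the stereocentre or the alkenes.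

Compound list

1 | (S)-citronellol | OCC[C@@H](C)CCC=C(C)C | starting material
2 | (S)-tert-butyl[(3,7-dimethyloct-6-en-1-yl)oxy]dimethylsilane | CC(C)(C)[Si](C)(C)OCC[C@@H](C)CCC=C(C)C | intermediate
3 | ozonide of 2: 5-[(S)-5-(tert-butyldimethylsilyloxy)-3-methylpentyl]-3,3-dimethyl-1,2,4-trioxolane (both epimers at the ring CH) | CC(C)(C)[Si](C)(C)OCC[C@@H](C)CCC1OOC(C)(C)O1 | intermediate
4 | (S)-6-(tert-butyldimethylsilyloxy)-4-methylhexan-1-ol | OCCC[C@H](C)CCO[Si](C)(C)C(C)(C)C | intermediate
5 | (S)-tert-butyl[(6-iodo-3-methylhexyl)oxy]dimethylsilane | ICCC[C@H](C)CCO[Si](C)(C)C(C)(C)C | intermediate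
6 | 2,3-dihydrofuran | C1=COCC1 | starting material
7 | 5-lithio-2,3-dihydrofuran | [Li]C1=CCCO1 | intermediate
8 | iodomethane | CI | starting material
9 | (S)-6-(tert-butyldimethylsilyloxy)-4-methylhexyllithium | [Li]CCC[C@H](C)CCO[Si](C)(C)C(C)(C)C | intermediate
10 | lithium [(S)-6-(tert-butyldimethylsilyloxy)-4-methylhexyl](4,5-dihydrofuran-2-yl)cuprate | [Li+].CC(C)(C)[Si](C)(C)OCC[C@@H](C)CCC[Cu-]C1=CCCO1 | intermediate
11 | lithium (S,Z)-10-(tert-butyldimethylsilyloxy)-4-cuprio-8-methyldec-3-en-1-olate (copper cis to the CH2CH2O arm) | [Li]OCC/C=C(\[Cu])CCC[C@H](C)CCO[Si](C)(C)C(C)(C)C | intermediate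
12 | (S,E)-10-(tert-butyldimethylsilyloxy)-4,8-dimethyldec-3-en-1-ol | OCC/C=C(\C)CCC[C@H](C)CCO[Si](C)(C)C(C)(C)C | intermediate
13 | (S,E)-tert-butyl[(10-iodo-3,7-dimethyldec-7-en-1-yl)oxy]dimethylsilane | ICC/C=C(\C)CCC[C@H](C)CCO[Si](C)(C)C(C)(C)C | intermediate
14 | (S,E)-10-(tert-butyldimethylsilyloxy)-4,8-dimethyldec-3-en-1-yllithium | [Li]CC/C=C(\C)CCC[C@H](C)CCO[Si](C)(C)C(C)(C)C | intermediate
15 | lithium [(S,E)-10-(tert-butyldimethylsilyloxy)-4,8-dimethyldec-3-en-1-yl](4,5-dihydrofuran-2-yl)cuprate | [Li+].CC(C)(C)[Si](C)(C)OCC[C@@H](C)CCC/C(C)=C/CC[Cu-]C1=CCCO1 | intermediate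
16 | lithium (S,3Z,7E)-14-(tert-butyldimethylsilyloxy)-4-cuprio-8,12-dimethyltetradeca-3,7-dien-1-olate (copper cis to the CH2CH2O arm) | [Li]OCC/C=C(\[Cu])CC/C=C(\C)CCC[C@H](C)CCO[Si](C)(C)C(C)(C)C | intermediate
17 | (S,3E,7E)-14-(tert-butyldimethylsilyloxy)-4,8,12-trimethyltetradeca-3,7-dien-1-ol | OCC/C=C(\C)CC/C=C(\C)CCC[C@H](C)CCO[Si](C)(C)C(C)(C)C | intermediate
18 | (S,7E,11E)-tert-butyl[(14-iodo-3,7,11-trimethyltetradeca-7,11-dien-1-yl)oxy]dimethylsilane | ICC/C=C(\C)CC/C=C(\C)CCC[C@H](C)CCO[Si](C)(C)C(C)(C)C | intermediate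
19 | 3-bromofuran | Brc1ccoc1 | starting material
20 | [(S,3E,7E)-14-(tert-butyldimethylsilyloxy)-4,8,12-trimethyltetradeca-3,7-dien-1-yl]zinc iodide | I[Zn]CC/C=C(\C)CC/C=C(\C)CCC[C@H](C)CCO[Si](C)(C)C(C)(C)C | intermediate
21 | tert-butyl{[(S,7E,11E)-14-(furan-3-yl)-3,7,11-trimethyltetradeca-7,11-dien-1-yl]oxy}dimethylsilane | CC(C)(C)[Si](C)(C)OCC[C@@H](C)CCC/C(C)=C/CC/C(C)=C/CCc1ccoc1 | intermediate
22 | (S,7E,11E)-14-(furan-3-yl)-3,7,11-trimethyltetradeca-7,11-dien-1-ol | OCC[C@@H](C)CCC/C(C)=C/CC/C(C)=C/CCc1ccoc1 | intermediate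
23 | (S,7E,11E)-14-(furan-3-yl)-3,7,11-trimethyltetradeca-7,11-dienal | O=CC[C@@H](C)CCC/C(C)=C/CC/C(C)=C/CCc1ccoc1 | intermediate
24 | (3S,7E,11E)-14-(furan-3-yl)-3,7,11-trimethyltetradeca-1,7,11-trien-1-yl nonafluorobutane-1-sulfonate (both isomers at the enol alkene) | FC(F)(F)C(F)(F)C(F)(F)C(F)(F)S(=O)(=O)OC=C[C@@H](C)CCC/C(C)=C/CC/C(C)=C/CCc1ccoc1 | intermediate
25 | 3-[(S,3E,7E)-4,8,12-trimethyltetradeca-3,7-dien-13-yn-1-yl]furan | C#C[C@@H](C)CCC/C(C)=C/CC/C(C)=C/CCc1ccoc1 | intermediate
26 | methyl chloroformate | COC(=O)Cl | starting material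
27 | lithium acetylide of 25 | [Li]C#C[C@@H](C)CCC/C(C)=C/CC/C(C)=C/CCc1ccoc1 | intermediate
28 | methyl (S,8E,12E)-15-(furan-3-yl)-4,8,12-trimethylpentadeca-8,12-dien-2-ynoate | COC(=O)C#C[C@@H](C)CCC/C(C)=C/CC/C(C)=C/CCc1ccoc1 | intermediate
29 | methyl (S,2E,8E,12E)-15-(furan-3-yl)-4,8,12-trimethyl-2-(tributylstannyl)pentadeca-2,8,12-trienoate | COC(=O)/C(=C\[C@@H](C)CCC/C(C)=C/CC/C(C)=C/CCc1ccoc1)[Sn](CCCC)(CCCC)CCCC | intermediate
30 | methyl (S,2E,8E,12E)-15-(furan-3-yl)-2-iodo-4,8,12-trimethylpentadeca-2,8,12-trienoate | COC(=O)/C(I)=C\[C@@H](C)CCC/C(C)=C/CC/C(C)=C/CCc1ccoc1 | intermediate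
31 | propanoic acid | CCC(=O)O | starting material
32 | cuprous propanoate (EtCO2Cu) | CCC(=O)[O-].[Cu+] | intermediate
33 | methyl (S,2E,8E,12E)-15-(furan-3-yl)-4,8,12-trimethyl-2-(propanoyloxy)pentadeca-2,8,12-trienoate | COC(=O)/C(OC(=O)CC)=C\[C@@H](C)CCC/C(C)=C/CC/C(C)=C/CCc1ccoc1 | intermediate
34 | (E)-5-[(2S,6E,10E)-13-(furan-3-yl)-2,6,10-trimethyltrideca-6,10-dien-1-ylidene]-4-hydroxy-3-methylfuran-2(5H)-one | OC1=C(C)C(=O)O/C1=C/[C@@H](C)CCC/C(C)=C/CC/C(C)=C/CCc1ccoc1 | intermediate
35 | hexadecanoyl chloride (palmitoyl chloride) | CCCCCCCCCCCCCCCC(=O)Cl | starting material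
36 | (E)-5-[(2S,6E,10E)-13-(furan-3-yl)-2,6,10-trimethyltrideca-6,10-dien-1-ylidene]-3-methyl-2-oxo-2,5-dihydrofuran-4-yl hexadecanoate (CNP0269639.1) | CCCCCCCCCCCCCCCC(=O)OC1=C(C)C(=O)O/C1=C/[C@@H](C)CCC/C(C)=C/CC/C(C)=C/CCc1ccoc1 | target

Total step count: 17. Longest linear sequence: 16 steps (steps 1–3 and 5–17 from 1); step 4 is a one-step side branch that makes reagent 7 and is carried out freshly before step 5 and again before step 7.

Steps most likely to fail

1. Step 5, the key step, whose operation is repeated in step 7. The alkyl ligand may fail to migrate before the mixed cuprate decomposes, or the alkenylcopper may be protonated or dimerise oxidatively instead of being methylated. The fallback builds the same alkene in two stages and sets out from iodide 5. The lithiated enol ether 7 is alkylated directly on carbon by 5 (THF, −30 → 20 °C) to give tert-butyl{[(S)-6-(4,5-dihydrofuran-2-yl)-3-methylhexyl]oxy}dimethylsilane F1. Nickel-catalysed Kumada-type ring-opening coupling of F1 with MeMgBr (NiCl2(PPh3)2, PhMe, reflux) then replaces the enol ether C–O bond by C–CH3 with retention, so the methyl group again ends cis to the hydroxyethyl arm. The route is rejoined at homoallylic alcohol 12.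

2. Step 12. Syn-elimination from the E-configured alkenyl nonaflate may be incomplete, the aldehyde may self-condense under the strong base, or the base may isomerise the new alkyne towards an allene and so erase the stereocentre. The fallback avoids enolisation altogether and sets out from aldehyde 23. Hydrazine hydrate (EtOH, 20 °C) should give (S,7E,11E)-14-(furan-3-yl)-3,7,11-trimethyltetradeca-7,11-dienal hydrazone F2. Barton-type oxidation of F2 with I2 and tetramethylguanidine (Et2O, 0 °C), followed by DBU on the crude product, should give 3-[(S,3E,7E,13E)-14-iodo-4,8,12-trimethyltetradeca-3,7,13-trien-1-yl]furan F3. LiN(iPr)2 (2.2 equiv, THF, −78 → 0 °C) dehydroiodinates F3 to the lithium acetylide 27, which is acylated with 26 as in step 13. The route is rejoined at ynoate 28.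

3. Step 15. C–O bond formation at the hindered, electron-poor alkenyl iodide may be slow, leaving time for reductive loss of iodine or for E/Z isomerisation at the alkenylcopper stage. The fallback reverses the polarity of the coupling and sets out from iodide 30. Miyaura borylation (B2pin2, PdCl2(PPh3)2, PPh3, KOPh, PhMe, 50 °C) should give, with retention, methyl (S,2Z,8E,12E)-15-(furan-3-yl)-4,8,12-trimethyl-2-(4,4,5,5-tetramethyl-1,3,2-dioxaborolan-2-yl)pentadeca-2,8,12-trienoate F4. KHF2 (MeOH–H2O) converts F4 into potassium [(S,2Z,8E,12E)-15-(furan-3-yl)-1-methoxy-4,8,12-trimethyl-1-oxopentadeca-2,8,12-trien-2-yl]trifluoroborate F5. Chan–Lam-type oxidative coupling of F5 with propanoic acid 31 (CuBr cat., DMAP, 4 Å molecular sieves, O2, CH2Cl2) then forms the same alkenyl C–O bond with retention. The route is rejoined at enol propanoate 33.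

Further compounds

F1 | step 5 | tert-butyl{[(S)-6-(4,5-dihydrofuran-2-yl)-3-methylhexyl]oxy}dimethylsilane | CC(C)(C)[Si](C)(C)OCC[C@@H](C)CCCC1=CCCO1
F2 | step 12 | (S,7E,11E)-14-(furan-3-yl)-3,7,11-trimethyltetradeca-7,11-dienal hydrazone | NN=CC[C@@H](C)CCC/C(C)=C/CC/C(C)=C/CCc1ccoc1
F3 | step 12 | 3-[(S,3E,7E,13E)-14-iodo-4,8,12-trimethyltetradeca-3,7,13-trien-1-yl]furan | I/C=C/[C@@H](C)CCC/C(C)=C/CC/C(C)=C/CCc1ccoc1
F4 | step 15 | methyl (S,2Z,8E,12E)-15-(furan-3-yl)-4,8,12-trimethyl-2-(4,4,5,5-tetramethyl-1,3,2-dioxaborolan-2-yl)pentadeca-2,8,12-trienoate | COC(=O)/C(B1OC(C)(C)C(C)(C)O1)=C\[C@@H](C)CCC/C(C)=C/CC/C(C)=C/CCc1ccoc1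
F5 | step 15 | potassium [(S,2Z,8E,12E)-15-(furan-3-yl)-1-methoxy-4,8,12-trimethyl-1-oxopentadeca-2,8,12-trien-2-yl]trifluoroborate | [K+].COC(=O)/C(=C\[C@@H](C)CCC/C(C)=C/CC/C(C)=C/CCc1ccoc1)[B-](F)(F)F
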